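**Retrosynthetic overview**
- The target is a 3,6''-biflavone. The last step frees O5 and O5'' (methyl ethers peri to the two carbonyls) and O4''' (benzyl) with BCl3; before that, ring C'' of flavone 2 is closed by cyclodehydration of a 1,3-diketone made by aroylation of a C-acetyl group on ring A''.
- Key disconnection: C4–C4a of flavone 1. The feature used is that C4 (the carbonyl carbon of flavone 1) is bonded to C3, and C3 carries ring A'' through C6'', whose oxygen O5'' is ortho to the C3–C6'' bond. C4 and O5'' are therefore tied together as the five-membered lactone of a benzofuran-2(3H)-one; the lactone carbonyl is handed to the 3,5-dimethoxyphenoxy ring (future ring A) as the C4 ketone while O5'' is released.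
- The lactone precursor comes from 4,6-bis(benzyloxy)benzofuran-2(3H)-one (from 3,5-bis(benzyloxy)phenol and ethyl glyoxylate; the C3–C6'' bond is its aryl–CH2 bond) by C3-anisoylation, enol triflation and displacement with 3,5-dimethoxyphenoxide.
- The hydroxyl released in the key step directs acetylation to its ortho carbon and is then capped as a methyl ether, so only the oxygen para to the biaryl bond can close ring C'' (3,6''- and not 3,8''-linkage).
- Ring order: benzofuranone lactone (temporary), then ring C of flavone 1 (step 6), then ring C'' of flavone 2 (step 11); rings A, B, A'' and B'' come intact from the building blocks.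

Key step: step 6

Assumption: the C3–C6'' biaryl axis is not treated as a stereo-element (the target carries no axial descriptor). Compound 3 is racemic and its stereocentre is removed in step 2. The exocyclic alkenes of 7, 8 and 10 are drawn Z (oxygen substituent cis to the lactone carbonyl), but either geometry should serve.

Step 1
Reactants: 1 3,5-bis(benzyloxy)phenol; 2 ethyl glyoxylate
Product: 3 ethyl 2-[2,4-bis(benzyloxy)-6-hydroxyphenyl]-2-hydroxyacetate (racemic)
Conditions: EtMgBr (1.0 equiv), Et2O, 0 °C; solvent switch to PhMe/CH2Cl2; 2 (1.2 equiv), 0 °C to rt; aq. NH4Cl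
Reagents that add atoms: none
Why: The bromomagnesium phenoxide should deliver the glyoxylate carbonyl to the ring carbon next to the phenol oxygen through a chelated six-membered transition state (ortho-selective Friedel-Crafts hydroxyalkylation of a metal phenoxide); both ortho carbons of 1 are equivalent, and the carbinol stereocentre forms racemic and is removed in step 2.

Step 2
Reactants: 3 ethyl 2-[2,4-bis(benzyloxy)-6-hydroxyphenyl]-2-hydroxyacetate
Product: 5 lactone 4,6-bis(benzyloxy)benzofuran-2(3H)-one, via ethyl arylacetate 4 (not isolated)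
Conditions: Et3SiH (3 equiv), CF3CO2H (10 equiv), CH2Cl2, 0 °C to rt; then TsOH·H2O (cat.), PhMe, 80 °C
Reagents that add atoms: none
Why: Ionic hydrogenation (acid ionises the benzylic hydroxyl to a cation stabilised by three ring oxygens and the silane delivers hydride) followed by acid-catalysed lactonisation of the 2-hydroxyphenylacetic ester; carrying the benzyl ethers in from the phenol avoids a base benzylation of the lactone, which would alkylate its acidic C3 methylene.

Step 3
Reactants: 5 4,6-bis(benzyloxy)benzofuran-2(3H)-one; 6 4-methoxybenzoyl chloride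
Product: 7 (Z)-4,6-bis(benzyloxy)-3-[hydroxy(4-methoxyphenyl)methylene]benzofuran-2(3H)-one (enol form of the 3-aroyl lactone)
Conditions: LiN(SiMe3)2 (2.2 equiv), THF, −78 °C; 6 (1.05 equiv), −78 to 0 °C; aq. NH4Cl
Reagents that add atoms: none
Why: Claisen-type C-acylation of the lactone enolate, in which the second equivalent of base deprotonates the product so that the chelated C-acyl enolate is the thermodynamic sink; no stereocentre is formed.

Step 4
Reactants: 7 (Z)-4,6-bis(benzyloxy)-3-[hydroxy(4-methoxyphenyl)methylene]benzofuran-2(3H)-one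
Product: 8 (Z)-4,6-bis(benzyloxy)-3-[(4-methoxyphenyl)(trifluoromethylsulfonyloxy)methylene]benzofuran-2(3H)-one
Conditions: Tf2O (1.1 equiv), iPr2NEt (1.3 equiv), CH2Cl2, −78 °C
Reagents that add atoms: trifluoromethanesulfonic anhydride, O=S(=O)(OS(=O)(=O)C(F)(F)F)C(F)(F)F
Why: Enol triflate formation of a 1,3-dicarbonyl compound by O-sulfonylation of the ketone-derived enol oxygen; sulfonylation at the lactone oxygen would give a ketene-acetal triflate and should be disfavoured.

Step 5
Reactants: 8 enol triflate; 9 3,5-dimethoxyphenol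
Product: 10 (Z)-4,6-bis(benzyloxy)-3-[(3,5-dimethoxyphenoxy)(4-methoxyphenyl)methylene]benzofuran-2(3H)-one
Conditions: Cs2CO3 (1.2 equiv), MeCN, 0 °C to rt
Reagents that add atoms: none
Why: Addition-elimination (vinylic nucleophilic substitution) of the phenoxide at the beta carbon of the sulfonyloxy-substituted unsaturated lactone, as with 4-sulfonyloxycoumarins; either alkene geometry is acceptable because the push-pull alkene equilibrates in step 6.

Step 6
Reactants: 10 (Z)-4,6-bis(benzyloxy)-3-[(3,5-dimethoxyphenoxy)(4-methoxyphenyl)methylene]benzofuran-2(3H)-one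
Product: 11 3-[2,4-bis(benzyloxy)-6-hydroxyphenyl]-5,7-dimethoxy-2-(4-methoxyphenyl)-4H-chromen-4-one
Conditions: BF3·OEt2 (4 equiv), ClCH2CH2Cl, rt to 60 °C; aq. NaHCO3
Reagents that add atoms: none
Why: Proposed new method: BF3 binds the lactone carbonyl, and the ortho carbon of the 3,5-dimethoxyphenoxy ring (activated ortho/para by three oxygens) attacks the lactone carbonyl carbon lying cis to it across the exocyclic alkene; collapse of the tetrahedral intermediate (or of the equivalent acylium/phenoxide pair) expels the ring A'' phenoxide and rearomatisation gives the 4-pyranone, so the lactone serves both as acyl donor and as mask of the ortho hydroxyl. The closest known reactions are the Ruhemann flavone synthesis (acid-mediated Friedel-Crafts closure of 3-aryloxycinnamic acids) and Fries-type acyl transfer from aryl esters. The pyranone closes 6-exo-trig at the carbonyl carbon, forming C4–C4a, and no stereocentre is created. The step needs the aryloxy group cis to the lactone carbonyl, which the Lewis acid should secure because the push-pull alkene rotates through its oxocarbenium form and only the cis isomer is drained; it needs attack by the phenoxy ring and not the 4-methoxyphenyl ring, whose ortho carbons are meta to methoxy and would lead to a strained indenone; and it needs one regiochemistry, which the equivalence of the two ortho carbons of the symmetric phenoxy ring guarantees. The benzyl ethers should tolerate BF3·OEt2 at this temperature, and the gain of an aromatic vinylogous-ester pyranone at the cost of a strained aryl lactone is the expected driving force.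

Step 7
Reactants: 11 3-[2,4-bis(benzyloxy)-6-hydroxyphenyl]-5,7-dimethoxy-2-(4-methoxyphenyl)-4H-chromen-4-one
Product: 13 acetophenone 3-[3-acetyl-4,6-bis(benzyloxy)-2-hydroxyphenyl]-5,7-dimethoxy-2-(4-methoxyphenyl)-4H-chromen-4-one, via O-acetyl flavone 12 (not isolated)
Conditions: Ac2O (1.5 equiv), BF3·OEt2 (3 equiv), CH2Cl2, 0 to 40 °C; aq. NaOAc
Reagents that add atoms: acetic anhydride, CC(=O)OC(C)=O
Why: O-acetylation followed by boron-mediated Fries rearrangement (Friedel-Crafts acetylation) should place the acetyl group on the only free carbon ortho to the phenol, where boron chelation between phenol oxygen and new carbonyl stabilises the product, the usual outcome for 3,5-dialkoxyphenols; the other free carbon lies between two benzyloxy groups and gains no chelation.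

Step 8
Reactants: 13 3-[3-acetyl-4,6-bis(benzyloxy)-2-hydroxyphenyl]-5,7-dimethoxy-2-(4-methoxyphenyl)-4H-chromen-4-one
Product: 14 3-[3-acetyl-4,6-bis(benzyloxy)-2-methoxyphenyl]-5,7-dimethoxy-2-(4-methoxyphenyl)-4H-chromen-4-one
Conditions: MeI (5 equiv), K2CO3, DMF, 50 °C
Reagents that add atoms: iodomethane, CI
Why: Williamson methylation of the chelated, hindered phenol under forcing carbonate conditions; the cap blocks the oxygen ortho to the biaryl bond from closing ring C'' and leaves it peri to the future C4'' carbonyl, from where BCl3 removes it in step 12.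

Step 9
Reactants: 14 3-[3-acetyl-4,6-bis(benzyloxy)-2-methoxyphenyl]-5,7-dimethoxy-2-(4-methoxyphenyl)-4H-chromen-4-one
Product: 15 3-(3-acetyl-4,6-dihydroxy-2-methoxyphenyl)-5,7-dimethoxy-2-(4-methoxyphenyl)-4H-chromen-4-one
Conditions: H2 (1 atm), Pd/C (10%), EtOAc/MeOH, rt
Reagents that add atoms: none
Why: Hydrogenolysis of the two aryl benzyl ethers over palladium on carbon; the tetrasubstituted flavone alkene, the aryl ketone and the methyl ethers should be untouched at one atmosphere and room temperature.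

Step 10
Reactants: 15 3-(3-acetyl-4,6-dihydroxy-2-methoxyphenyl)-5,7-dimethoxy-2-(4-methoxyphenyl)-4H-chromen-4-one; 16 4-(benzyloxy)benzoyl chloride
Product: 17 1-[4-(benzyloxy)phenyl]-3-{3-[5,7-dimethoxy-2-(4-methoxyphenyl)-4-oxo-4H-chromen-3-yl]-4,6-dihydroxy-2-methoxyphenyl}propane-1,3-dione
Conditions: LiN(SiMe3)2 (4.2 equiv), THF, −78 to −10 °C; 16 (1.05 equiv), −78 °C to rt; aq. HCl
Reagents that add atoms: none
Why: Claisen-type C-aroylation of the lithium polyanion (two phenoxides and the methyl ketone enolate) by the acid chloride should give the 1,3-diketone of a Baker-Venkataraman sequence in one operation without hydroxyl protection.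

Step 11
Reactants: 17 1-[4-(benzyloxy)phenyl]-3-{3-[5,7-dimethoxy-2-(4-methoxyphenyl)-4-oxo-4H-chromen-3-yl]-4,6-dihydroxy-2-methoxyphenyl}propane-1,3-dione
Product: 18 2-[4-(benzyloxy)phenyl]-6-[5,7-dimethoxy-2-(4-methoxyphenyl)-4-oxo-4H-chromen-3-yl]-7-hydroxy-5-methoxy-4H-chromen-4-one
Conditions: AcOH, H2SO4 (cat.), 95 °C
Reagents that add atoms: none
Why: Acid-catalysed cyclodehydration of a 2-hydroxyaryl 1,3-diketone (closing stage of the Baker-Venkataraman flavone synthesis); the only free hydroxyl ortho to the diketone is the one para to the biaryl bond, so ring C'' can close in one sense only and the 3,6''-linkage results.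

Step 12
Reactants: 18 2-[4-(benzyloxy)phenyl]-6-[5,7-dimethoxy-2-(4-methoxyphenyl)-4-oxo-4H-chromen-3-yl]-7-hydroxy-5-methoxy-4H-chromen-4-one
Product: 19 6-[5-hydroxy-7-methoxy-2-(4-methoxyphenyl)-4-oxo-4H-chromen-3-yl]-5,7-dihydroxy-2-(4-hydroxyphenyl)-4H-chromen-4-one (target, CNP0273448.0)
Conditions: BCl3 (8 equiv), C6HMe5 (5 equiv), CH2Cl2, −78 °C to rt; MeOH, then aq. work-up
Reagents that add atoms: none
Why: Chelation-assisted ether cleavage by BCl3 should remove the two methyl ethers peri to the C4 and C4'' carbonyls and the 4'''-benzyl ether (benzyl cation trapped by pentamethylbenzene), while the non-chelated 7- and 4'-methyl ethers are not cleaved by BCl3 under these conditions.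

**Compound list**
1 | 3,5-bis(benzyloxy)phenol | Oc1cc(OCc2ccccc2)cc(OCc2ccccc2)c1 | starting material
2 | ethyl glyoxylate (ethyl 2-oxoacetate) | CCOC(=O)C=O | starting material
3 | ethyl 2-[2,4-bis(benzyloxy)-6-hydroxyphenyl]-2-hydroxyacetate (racemic) | CCOC(=O)C(O)c1c(O)cc(OCc2ccccc2)cc1OCc1ccccc1 | intermediate
4 | ethyl 2-[2,4-bis(benzyloxy)-6-hydroxyphenyl]acetate (formed in the flask in step 2, not isolated) | CCOC(=O)Cc1c(O)cc(OCc2ccccc2)cc1OCc1ccccc1 | intermediate
5 | 4,6-bis(benzyloxy)benzofuran-2(3H)-one | O=C1Cc2c(OCc3ccccc3)cc(OCc3ccccc3)cc2O1 | intermediate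
6 | 4-methoxybenzoyl chloride | COc1ccc(C(Cl)=O)cc1 | starting material
7 | (Z)-4,6-bis(benzyloxy)-3-[hydroxy(4-methoxyphenyl)methylene]benzofuran-2(3H)-one | O=C1Oc2cc(OCc3ccccc3)cc(OCc3ccccc3)c2/C1=C(/O)c1ccc(OC)cc1 | intermediate
8 | (Z)-4,6-bis(benzyloxy)-3-[(4-methoxyphenyl)(trifluoromethylsulfonyloxy)methylene]benzofuran-2(3H)-one | O=C1Oc2cc(OCc3ccccc3)cc(OCc3ccccc3)c2/C1=C(/OS(=O)(=O)C(F)(F)F)c1ccc(OC)cc1 | intermediate
9 | 3,5-dimethoxyphenol | COc1cc(O)cc(OC)c1 | starting material
10 | (Z)-4,6-bis(benzyloxy)-3-[(3,5-dimethoxyphenoxy)(4-methoxyphenyl)methylene]benzofuran-2(3H)-one | O=C1Oc2cc(OCc3ccccc3)cc(OCc3ccccc3)c2/C1=C(/Oc1cc(OC)cc(OC)c1)c1ccc(OC)cc1 | intermediate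
11 | 3-[2,4-bis(benzyloxy)-6-hydroxyphenyl]-5,7-dimethoxy-2-(4-methoxyphenyl)-4H-chromen-4-one | COc1ccc(-c2oc3cc(OC)cc(OC)c3c(=O)c2-c2c(O)cc(OCc3ccccc3)cc2OCc2ccccc2)cc1 | intermediate
12 | 3,5-bis(benzyloxy)-2-[5,7-dimethoxy-2-(4-methoxyphenyl)-4-oxo-4H-chromen-3-yl]phenyl acetate (formed in the flask in step 7, not isolated) | COc1ccc(-c2oc3cc(OC)cc(OC)c3c(=O)c2-c2c(OC(C)=O)cc(OCc3ccccc3)cc2OCc2ccccc2)cc1 | intermediate
13 | 3-[3-acetyl-4,6-bis(benzyloxy)-2-hydroxyphenyl]-5,7-dimethoxy-2-(4-methoxyphenyl)-4H-chromen-4-one | COc1ccc(-c2oc3cc(OC)cc(OC)c3c(=O)c2-c2c(O)c(C(C)=O)c(OCc3ccccc3)cc2OCc2ccccc2)cc1 | intermediate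
14 | 3-[3-acetyl-4,6-bis(benzyloxy)-2-methoxyphenyl]-5,7-dimethoxy-2-(4-methoxyphenyl)-4H-chromen-4-one | COc1ccc(-c2oc3cc(OC)cc(OC)c3c(=O)c2-c2c(OC)c(C(C)=O)c(OCc3ccccc3)cc2OCc2ccccc2)cc1 | intermediate
15 | 3-(3-acetyl-4,6-dihydroxy-2-methoxyphenyl)-5,7-dimethoxy-2-(4-methoxyphenyl)-4H-chromen-4-one | COc1ccc(-c2oc3cc(OC)cc(OC)c3c(=O)c2-c2c(OC)c(C(C)=O)c(O)cc2O)cc1 | intermediate
16 | 4-(benzyloxy)benzoyl chloride | O=C(Cl)c1ccc(OCc2ccccc2)cc1 | starting material
17 | 1-[4-(benzyloxy)phenyl]-3-{3-[5,7-dimethoxy-2-(4-methoxyphenyl)-4-oxo-4H-chromen-3-yl]-4,6-dihydroxy-2-methoxyphenyl}propane-1,3-dione | COc1ccc(-c2oc3cc(OC)cc(OC)c3c(=O)c2-c2c(OC)c(C(=O)CC(=O)c3ccc(OCc4ccccc4)cc3)c(O)cc2O)cc1 | intermediate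
18 | 2-[4-(benzyloxy)phenyl]-6-[5,7-dimethoxy-2-(4-methoxyphenyl)-4-oxo-4H-chromen-3-yl]-7-hydroxy-5-methoxy-4H-chromen-4-one | COc1ccc(-c2oc3cc(OC)cc(OC)c3c(=O)c2-c2c(O)cc3oc(-c4ccc(OCc5ccccc5)cc4)cc(=O)c3c2OC)cc1 | intermediate
19 | 6-[5-hydroxy-7-methoxy-2-(4-methoxyphenyl)-4-oxo-4H-chromen-3-yl]-5,7-dihydroxy-2-(4-hydroxyphenyl)-4H-chromen-4-one | COc1ccc(-c2oc3cc(OC)cc(O)c3c(=O)c2-c2c(O)cc3oc(-c4ccc(O)cc4)cc(=O)c3c2O)cc1 | target

**Step count and risks**
Total steps: 12. Longest linear sequence: 12 (steps 1 to 12, from 1 and 2).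

Steps most likely to fail:

1. Step 6 (proposed new method). The push-pull lactone carbonyl may be too weakly electrophilic for acyl transfer, or the benzyl ethers may be cleaved or migrate before the ring closes. The fallback replaces the lactone as acyl donor by an acid chloride in a classical Ruhemann sequence; it sets out from 10 and comes back at 11. K2CO3 in MeOH would open the aryl lactone of 10 to methyl (Z)-2-[2,4-bis(benzyloxy)-6-hydroxyphenyl]-3-(3,5-dimethoxyphenoxy)-3-(4-methoxyphenyl)acrylate F1, whose phenoxide would be alkylated in the same flask with allyl bromide to methyl (Z)-2-[2-(allyloxy)-4,6-bis(benzyloxy)phenyl]-3-(3,5-dimethoxyphenoxy)-3-(4-methoxyphenyl)acrylate F2. Saponification (KOSiMe3, THF) would give (Z)-2-[2-(allyloxy)-4,6-bis(benzyloxy)phenyl]-3-(3,5-dimethoxyphenoxy)-3-(4-methoxyphenyl)acrylic acid F3. Oxalyl chloride with catalytic DMF would give (Z)-2-[2-(allyloxy)-4,6-bis(benzyloxy)phenyl]-3-(3,5-dimethoxyphenoxy)-3-(4-methoxyphenyl)acryloyl chloride F4, and SnCl4 in CH2Cl2 at −40 °C would close it by intramolecular Friedel-Crafts acylation to 3-[2-(allyloxy)-4,6-bis(benzyloxy)phenyl]-5,7-dimethoxy-2-(4-methoxyphenyl)-4H-chromen-4-one F5. Tsuji-Trost deallylation (Pd(PPh3)4, morpholine) would then give 11.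

2. Step 5. The phenoxide may attack the sulfur of the triflate (returning the enolate of 7) or the lactone carbonyl faster than it adds to the hindered beta carbon. The fallback abandons sulfonate activation; it sets out from 7 and comes back at 10. Oxalyl chloride with catalytic DMF (Vilsmeier-type chlorination) would convert 7 into the vinylogous acid chloride (Z)-4,6-bis(benzyloxy)-3-[chloro(4-methoxyphenyl)methylene]benzofuran-2(3H)-one F6, which offers no second electrophilic site at the leaving group. Treatment of F6 with 9, K2CO3 and catalytic DABCO in MeCN (ammonium relay addition-elimination) would give 10.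

3. Step 7. Acetylation may occur para to the hydroxyl (between the two benzyloxy groups), or the Lewis acid may strip or shift benzyl groups. The fallback introduces the carbon under non-acidic, strictly ortho-directing conditions; it sets out from 11 and comes back at 13. Magnesium-mediated ortho-formylation (MgCl2, Et3N, paraformaldehyde, MeCN, reflux) would give 3-[4,6-bis(benzyloxy)-3-formyl-2-hydroxyphenyl]-5,7-dimethoxy-2-(4-methoxyphenyl)-4H-chromen-4-one F7. Grignard addition (MeMgBr, THF, −78 °C; the aldehyde should react well before the vinylogous-ester carbonyl) would give racemic 3-[4,6-bis(benzyloxy)-2-hydroxy-3-(1-hydroxyethyl)phenyl]-5,7-dimethoxy-2-(4-methoxyphenyl)-4H-chromen-4-one F8, and MnO2 oxidation of the benzylic alcohol would give 13.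

**Further compounds**
F1 | step 6 | methyl (Z)-2-[2,4-bis(benzyloxy)-6-hydroxyphenyl]-3-(3,5-dimethoxyphenoxy)-3-(4-methoxyphenyl)acrylate | COC(=O)/C(c1c(O)cc(OCc2ccccc2)cc1OCc1ccccc1)=C(\Oc1cc(OC)cc(OC)c1)c1ccc(OC)cc1
F2 | step 6 | methyl (Z)-2-[2-(allyloxy)-4,6-bis(benzyloxy)phenyl]-3-(3,5-dimethoxyphenoxy)-3-(4-methoxyphenyl)acrylate | COC(=O)/C(c1c(OCC=C)cc(OCc2ccccc2)cc1OCc1ccccc1)=C(\Oc1cc(OC)cc(OC)c1)c1ccc(OC)cc1
F3 | step 6 | (Z)-2-[2-(allyloxy)-4,6-bis(benzyloxy)phenyl]-3-(3,5-dimethoxyphenoxy)-3-(4-methoxyphenyl)acrylic acid | OC(=O)/C(c1c(OCC=C)cc(OCc2ccccc2)cc1OCc1ccccc1)=C(\Oc1cc(OC)cc(OC)c1)c1ccc(OC)cc1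
F4 | step 6 | (Z)-2-[2-(allyloxy)-4,6-bis(benzyloxy)phenyl]-3-(3,5-dimethoxyphenoxy)-3-(4-methoxyphenyl)acryloyl chloride | ClC(=O)/C(c1c(OCC=C)cc(OCc2ccccc2)cc1OCc1ccccc1)=C(\Oc1cc(OC)cc(OC)c1)c1ccc(OC)cc1
F5 | step 6 | 3-[2-(allyloxy)-4,6-bis(benzyloxy)phenyl]-5,7-dimethoxy-2-(4-methoxyphenyl)-4H-chromen-4-one | COc1ccc(-c2oc3cc(OC)cc(OC)c3c(=O)c2-c2c(OCC=C)cc(OCc3ccccc3)cc2OCc2ccccc2)cc1
F6 | step 5 | (Z)-4,6-bis(benzyloxy)-3-[chloro(4-methoxyphenyl)methylene]benzofuran-2(3H)-one | O=C1Oc2cc(OCc3ccccc3)cc(OCc3ccccc3)c2/C1=C(/Cl)c1ccc(OC)cc1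
F7 | step 7 | 3-[4,6-bis(benzyloxy)-3-formyl-2-hydroxyphenyl]-5,7-dimethoxy-2-(4-methoxyphenyl)-4H-chromen-4-one | COc1ccc(-c2oc3cc(OC)cc(OC)c3c(=O)c2-c2c(O)c(C=O)c(OCc3ccccc3)cc2OCc2ccccc2)cc1
F8 | step 7 | 3-[4,6-bis(benzyloxy)-2-hydroxy-3-(1-hydroxyethyl)phenyl]-5,7-dimethoxy-2-(4-methoxyphenyl)-4H-chromen-4-one (racemic) | COc1ccc(-c2oc3cc(OC)cc(OC)c3c(=O)c2-c2c(O)c(C(C)O)c(OCc3ccccc3)cc2OCc2ccccc2)cc1
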